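**Retrosynthetic overview**

1. Target 19 comes from buffered fluoride cleavage of the cyclic diisopropylsilylene 18, in which one silicon bridges O7 (phenol on ring A) and O3' (tertiary carbinol).
2. 18 comes from ring-closing metathesis of the silyl-tethered diene 17, forming C1'=C2'. The plan rests on this feature: the C1'=C2' olefin on C8 lies between O7 and O3', so the tether closes an 8-membered ring (O7, Si, O3', C3', C2', C1', C8, C7) fused to ring A that can hold the olefin only as Z.
3. 17 is assembled from iPr2Si(OTf)2 15, (2S)-7-hydroxy-8-vinylflavanone 9 and the (2R)-alkenol acetate 14.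
4. 9 comes from rhodium-catalysed asymmetric conjugate phenylation (sets C2) of 8-vinylchromone 6, made from 2,4-dihydroxyacetophenone by C3 iodination, closure of pyranone ring C and Stille vinylation.
5. 14 comes from (S)-2-methylglycidol by sulfonium-ylide homologation of the epoxide, then acetylation of the primary OH. Ring order: ring C (step 3), the temporary silacycle (step 12), opened again in step 13.

Key step: step 12

Numbering: flavanone numbering; the side chain is C1' to C4' counted from C8 (C4' is the CH2OAc carbon).

Assumption: the (S)-configured biaryl diphosphine in step 5 is taken to give (2S), by the enone-face model under which (S)-BINAP–rhodium gives (S)-3-arylcyclohexanones. If the sense is opposite on this chromone, the (R)-ligand is used and nothing else changes.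

**Route**

Step 1
Reactants: 1 2,4-dihydroxyacetophenone
Product: 2 2,4-dihydroxy-3-iodoacetophenone
Conditions: I2 (0.4 equiv), HIO3 (0.2 equiv), EtOH–H2O, 25–40 °C
Reagents that add atoms: iodine, [I][I]; iodic acid, OI(=O)=O
Why: Electrophilic aromatic iodination with iodic acid as oxidant should take C3, the position ortho to both hydroxyl groups, as resorcinol-type phenols are known to iodinate between the two oxygens; substoichiometric iodine limits di-iodination and any 5-iodo isomer is removed by crystallisation.

Step 2
Reactants: 2 2,4-dihydroxy-3-iodoacetophenone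
Product: 3 1-[2-hydroxy-3-iodo-4-(triisopropylsilyloxy)phenyl]ethanone
Conditions: iPr3SiCl (1.05 equiv), imidazole, CH2Cl2, 0 °C to rt
Reagents that add atoms: chlorotriisopropylsilane, CC(C)[Si](Cl)(C(C)C)C(C)C
Why: Chemoselective phenol silylation: the 2-OH is held in a hydrogen bond to the acetyl carbonyl and is flanked on both sides, so the silyl chloride should take the 4-OH.

Step 3
Reactants: 3 1-[2-hydroxy-3-iodo-4-(triisopropylsilyloxy)phenyl]ethanone
Product: 5 8-iodo-7-(triisopropylsilyloxy)chromen-4-one, via dimethylamino enone 4 (not isolated)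
Conditions: Me2NCH(OMe)2, toluene, 90 °C; then 2 M HCl, CH2Cl2, rt
Reagents that add atoms: N,N-dimethylformamide dimethyl acetal, COC(OC)N(C)C
Why: Enaminone formation by condensation of the methyl ketone with the amide acetal, then acid-promoted intramolecular conjugate addition of the 2-OH and loss of dimethylamine, closes pyranone ring C; the aryl triisopropylsilyl ether should tolerate the brief aqueous acid.

Step 4
Reactants: 5 8-iodo-7-(triisopropylsilyloxy)chromen-4-one
Product: 6 7-(triisopropylsilyloxy)-8-vinylchromen-4-one
Conditions: Bu3SnCH=CH2 (1.3 equiv), Pd(PPh3)4 (5 mol %), toluene, 100 °C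
Reagents that add atoms: tributyl(vinyl)stannane, C=C[Sn](CCCC)(CCCC)CCCC
Why: Stille cross-coupling at zerovalent palladium is base-free, so the nucleophile-sensitive pyranone and the aryl silyl ether are left alone, and it is run before C2 becomes a stereocentre.

Step 5
Reactants: 6 7-(triisopropylsilyloxy)-8-vinylchromen-4-one; 7 phenylboronic acid
Product: 8 (2S)-7-(triisopropylsilyloxy)-8-vinylflavanone
Conditions: [Rh(OH)(cod)]2 (1.5 mol %), (S)-2,2'-bis[bis(3,4,5-trifluorophenyl)phosphino]-6,6'-dimethoxy-1,1'-biphenyl [(S)-MeO-F12-BIPHEP, 3.3 mol %], H2O (2 equiv), CH2Cl2, 25 °C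
Reagents that add atoms: none
Why: Rhodium-catalysed asymmetric 1,4-addition of an arylboronic acid (Hayashi–Miyaura reaction) is a known route from chromones to flavanones with electron-poor biaryl diphosphines: the phenyl-rhodium species adds across C2=C3 on the face selected by the (S)-ligand to set (2S), water protonates the rhodium enolate, the twisted unactivated 8-vinyl group is not an acceptor for aryl-rhodium, and the base-free medium keeps the product from opening to the chalcone.

Step 6
Reactants: 8 (2S)-7-(triisopropylsilyloxy)-8-vinylflavanone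
Product: 9 (2S)-7-hydroxy-8-vinylflavanone
Conditions: Bu4NF (1.2 equiv), AcOH (1.2 equiv), THF, 0 °C
Reagents that add atoms: none
Why: Fluoride cleavage of the aryl silyl ether, buffered with acetic acid so that no enolate forms that could open the flavanone by retro-oxa-Michael elimination and racemise C2.

Step 7
Reactants: 10 (S)-2-methylglycidol
Product: 11 tert-butyl{[(2R)-2-methyloxiran-2-yl]methoxy}diphenylsilane
Conditions: t-BuPh2SiCl, imidazole, CH2Cl2, 0 °C to rt
Reagents that add atoms: tert-butyl(chloro)diphenylsilane, CC(C)(C)[Si](Cl)(c1ccccc1)c1ccccc1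
Why: Silylation of the primary alcohol without forming an alkoxide avoids the degenerate Payne rearrangement; the stereocentre is untouched and its descriptor changes from S to R only through the CIP priorities.

Step 8
Reactants: 11 tert-butyl{[(2R)-2-methyloxiran-2-yl]methoxy}diphenylsilane
Product: 12 (2R)-1-(tert-butyldiphenylsilyloxy)-2-methylbut-3-en-2-ol
Conditions: Me3S+ I− (3 equiv), n-BuLi (2.9 equiv), THF, −10 °C to rt
Reagents that add atoms: trimethylsulfonium iodide, C[S+](C)C.[I-]
Why: Epoxide-to-allylic-alcohol homologation with dimethylsulfonium methylide: the ylide opens the epoxide by SN2 attack at the unsubstituted CH2, a second equivalent of base eliminates dimethyl sulfide, and the epoxide CH2 becomes the vinyl CH; no bond to the quaternary carbon is broken, which is why the (S)-glycidol leads to the (R)-carbinol.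

Step 9
Reactants: 12 (2R)-1-(tert-butyldiphenylsilyloxy)-2-methylbut-3-en-2-ol
Product: 13 (2R)-2-methylbut-3-ene-1,2-diol
Conditions: Bu4NF, THF, 0 °C to rt; direct chromatography
Reagents that add atoms: none
Why: Fluoride desilylation; any silyl migration between the two oxygens under the basic conditions of step 8 is of no consequence, because both silyl ethers converge on the same diol.

Step 10
Reactants: 13 (2R)-2-methylbut-3-ene-1,2-diol
Product: 14 (2R)-2-hydroxy-2-methylbut-3-en-1-yl acetate
Conditions: Ac2O (1.05 equiv), Et3N, DMAP (5 mol %), CH2Cl2, −20 °C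
Reagents that add atoms: acetic anhydride, CC(=O)OC(C)=O
Why: Chemoselective acylation: with one equivalent of anhydride at low temperature the primary hydroxyl should be acetylated much faster than the tertiary one.

Step 11
Reactants: 14 (2R)-2-hydroxy-2-methylbut-3-en-1-yl acetate; 15 diisopropylsilyl bis(trifluoromethanesulfonate); 9 (2S)-7-hydroxy-8-vinylflavanone
Product: 17 [(2R)-1-acetoxy-2-methylbut-3-en-2-yl]oxy{[(2S)-4-oxo-2-phenyl-8-vinylchroman-7-yl]oxy}diisopropylsilane, via silyl monotriflate 16 (not isolated)
Conditions: 15 (1.0 equiv), 2,6-lutidine, CH2Cl2, −78 °C, 14 (1.1 equiv) added dropwise, to −20 °C; then 9 (0.9 equiv), imidazole, −20 °C to rt; Et3N-deactivated silica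
Reagents that add atoms: none
Why: Stepwise silyl ether formation from a silyl bis(triflate): the hindered tertiary alcohol should displace only one triflate at low temperature, and the acidic phenol then displaces the second; adding the ketone-bearing phenol last, with imidazole and not a trialkylamine, keeps the silyl triflate from converting the flavanone ketone into a silyl enol ether.

Step 12
Reactants: 17 [(2R)-1-acetoxy-2-methylbut-3-en-2-yl]oxy{[(2S)-4-oxo-2-phenyl-8-vinylchroman-7-yl]oxy}diisopropylsilane
Product: 18 cyclic diisopropylsilylene of the target (O7 and O3' bridged; (2S,3'R); Z olefin inside the 8-membered 1,3-dioxa-2-silacyclooctene fused to ring A)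
Conditions: second-generation Grubbs catalyst RuCl2(H2IMes)(PCy3)(=CHPh) (10 mol % in two portions), degassed toluene (0.002 M), 80 °C, argon sparge
Reagents that add atoms: none
Why: The ruthenium benzylidene exchanges onto the unhindered 8-vinyl group to give an aryl-substituted carbene at C1', which adds across the tethered C2'=CH2 group in an intramolecular [2+2] cycloaddition; cycloreversion of the ruthenacyclobutane forms C1'=C2' and a ruthenium methylidene that carries the chain and releases ethylene. The closest known reaction type is ring-closing metathesis of bis(alkoxy)silane-tethered dienes to 7- and 8-membered dioxasilacycles. The single ring closed is the 8-membered 1,3-dioxa-2-silacyclooct-5-ene (O7, Si, O3', C3', C2', C1', C8, C7) fused to ring A, closed by forming the endocyclic C1'=C2' bond. No stereocentre is created, and C2 and C3' are not touched. The selectivity needed is olefin geometry: a trans double bond cannot be accommodated in this benzo-fused 8-membered ring without prohibitive strain, so the ring enforces Z independently of the catalyst. Ring closure over oligomerisation is favoured by high dilution, by the two isopropyl groups on silicon and the fully substituted C3', which press the chain ends together, and by removal of ethylene.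

Step 13
Reactants: 18 cyclic diisopropylsilylene of the target
Product: 19 target, (2R,3Z)-2-hydroxy-4-[(2S)-7-hydroxy-4-oxo-2-phenylchroman-8-yl]-2-methylbut-3-en-1-yl acetate
Conditions: Bu4NF (3 equiv), AcOH (3 equiv), THF, 0 °C to rt, in the dark; pH 7 buffer work-up
Reagents that add atoms: none
Why: Fluoride cleavage of both Si–O bonds of the silaketal, kept near neutral with acetic acid so that neither base-driven acetate loss or flavanone ring-opening nor acid-driven cyclodehydration of the Z ortho-hydroxystyryl carbinol to a 2H-chromene should occur.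

**Compound list**

1 | 2,4-dihydroxyacetophenone | CC(=O)c1ccc(O)cc1O | starting material
2 | 2,4-dihydroxy-3-iodoacetophenone | CC(=O)c1ccc(O)c(I)c1O | intermediate
3 | 1-[2-hydroxy-3-iodo-4-(triisopropylsilyloxy)phenyl]ethanone | CC(=O)c1ccc(O[Si](C(C)C)(C(C)C)C(C)C)c(I)c1O | intermediate
4 | (E)-3-(dimethylamino)-1-[2-hydroxy-3-iodo-4-(triisopropylsilyloxy)phenyl]prop-2-en-1-one (not isolated) | CN(C)/C=C/C(=O)c1ccc(O[Si](C(C)C)(C(C)C)C(C)C)c(I)c1O | intermediate
5 | 8-iodo-7-(triisopropylsilyloxy)chromen-4-one | O=c1ccoc2c(I)c(O[Si](C(C)C)(C(C)C)C(C)C)ccc12 | intermediate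
6 | 7-(triisopropylsilyloxy)-8-vinylchromen-4-one | O=c1ccoc2c(C=C)c(O[Si](C(C)C)(C(C)C)C(C)C)ccc12 | intermediate
7 | phenylboronic acid | OB(O)c1ccccc1 | starting material
8 | (2S)-7-(triisopropylsilyloxy)-8-vinylflavanone | C=Cc1c(O[Si](C(C)C)(C(C)C)C(C)C)ccc2c1O[C@H](c1ccccc1)CC2=O | intermediate
9 | (2S)-7-hydroxy-8-vinylflavanone | C=Cc1c(O)ccc2c1O[C@H](c1ccccc1)CC2=O | intermediate
10 | (S)-2-methylglycidol | C1[C@@](C)(O1)CO | starting material
11 | tert-butyl{[(2R)-2-methyloxiran-2-yl]methoxy}diphenylsilane | C1[C@@](C)(O1)CO[Si](c2ccccc2)(c2ccccc2)C(C)(C)C | intermediate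
12 | (2R)-1-(tert-butyldiphenylsilyloxy)-2-methylbut-3-en-2-ol | C=C[C@@](C)(O)CO[Si](c1ccccc1)(c1ccccc1)C(C)(C)C | intermediate
13 | (2R)-2-methylbut-3-ene-1,2-diol | C=C[C@@](C)(O)CO | intermediate
14 | (2R)-2-hydroxy-2-methylbut-3-en-1-yl acetate | CC(=O)OC[C@](C)(O)C=C | intermediate
15 | diisopropylsilyl bis(trifluoromethanesulfonate) | CC(C)[Si](OS(=O)(=O)C(F)(F)F)(OS(=O)(=O)C(F)(F)F)C(C)C | starting material
16 | [(2R)-1-acetoxy-2-methylbut-3-en-2-yl]oxy(diisopropyl)silyl trifluoromethanesulfonate (not isolated) | CC(=O)OC[C@](C)(O[Si](OS(=O)(=O)C(F)(F)F)(C(C)C)C(C)C)C=C | intermediate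
17 | [(2R)-1-acetoxy-2-methylbut-3-en-2-yl]oxy{[(2S)-4-oxo-2-phenyl-8-vinylchroman-7-yl]oxy}diisopropylsilane | CC(=O)OC[C@](C)(O[Si](C(C)C)(C(C)C)Oc1ccc2c(c1C=C)O[C@H](c1ccccc1)CC2=O)C=C | intermediate
18 | cyclic diisopropylsilylene of the target (O7 and O3' bridged; (2S,3'R); Z olefin in the 8-membered ring) | CC(=O)OC[C@](C)(O1)/C=C\c2c(O[Si]1(C(C)C)C(C)C)ccc3c2O[C@H](c2ccccc2)CC3=O | intermediate
19 | (2R,3Z)-2-hydroxy-4-[(2S)-7-hydroxy-4-oxo-2-phenylchroman-8-yl]-2-methylbut-3-en-1-yl acetate | CC(=O)OC[C@](C)(O)/C=C\c1c(O)ccc2c1O[C@H](c1ccccc1)CC2=O | target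

**Step count and risks**

Total step count: 13. Longest linear sequence: 9 steps (steps 1 to 6, then 11 to 13); the side-chain fragment takes steps 7 to 10.

Steps most likely to fail:

1. Step 12. After loading on the styrene, the carbene may engage the vinyl group on the fully substituted, silyloxy-bearing C3' too slowly, so that intermolecular dimerisation through the styrene and carbene decay overtake ring closure. Fallback, which sets the geometry photochemically and not by ring constraint: it sets out from 8 and 14 and rejoins the route at 19. Cross-metathesis of 8 with an excess of 14, whose free tertiary allylic hydroxyl makes it a better partner than its bulky silyl ether, using the second-generation Hoveyda–Grubbs catalyst RuCl2(H2IMes)(=CH-C6H4-2-OiPr) in CH2Cl2 at 40 °C, should give the E-configured 7-O-triisopropylsilyl styryl carbinol F1. Triplet-sensitised E-to-Z isomerisation with fac-Ir(ppy)3 under blue light in MeCN should then enrich the Z-configured silyl ether F2, because the Z isomer is twisted out of conjugation by its two ortho oxygens and the quaternary C3' and is a poorer energy acceptor, while the silyl group blocks phenol-driven chromene formation. Buffered Bu4NF/AcOH as in step 13 then gives 19.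

2. Step 5. The aryl-rhodium intermediate may be bound or diverted by the 8-vinyl group, stalling the conjugate addition on the already electron-rich 7-silyloxychromone. Fallback, which reverses the order of coupling and stereocentre formation: it sets out from 5 and rejoins at 8. The same rhodium-catalysed phenylation is run on iodochromone 5, which has no olefin besides the enone and whose aryl iodide should be inert to monovalent rhodium at 25 °C, giving (2S)-8-iodo-7-(triisopropylsilyloxy)flavanone F3. Base-free Stille vinylation (Bu3SnCH=CH2, Pd(PPh3)4, toluene, 90 °C) then gives 8 without the basic conditions that would epimerise C2 through the chalcone.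

3. Step 11. Redistribution at silicon to symmetrical bis(alkoxy) or bis(aryloxy) silanes, silylation of the flavanone enol by the triflate, or hydrolysis of the aryloxy–silicon bond during purification may erode the unsymmetrical silaketal. Fallback, which builds the tether from a monofunctional hydrosilane: it sets out from 14 and rejoins at 17. Silylation of 14 with chlorodiisopropylsilane and imidazole in CH2Cl2 should give the isolable hydrosilyl ether F4. N-bromosuccinimide in CH2Cl2 at 0 °C converts its Si–H into the silyl bromide F5, used in the same flask. Addition of 9 with Et3N and catalytic DMAP then gives 17; the bromide is a milder electrophile than the triflate and should not silylate the ketone.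

**Further compounds**

F1 | step 12 | (2R,3E)-2-hydroxy-2-methyl-4-[(2S)-4-oxo-2-phenyl-7-(triisopropylsilyloxy)chroman-8-yl]but-3-en-1-yl acetate | CC(=O)OC[C@](C)(O)/C=C/c1c(O[Si](C(C)C)(C(C)C)C(C)C)ccc2c1O[C@H](c1ccccc1)CC2=O
F2 | step 12 | (2R,3Z)-2-hydroxy-2-methyl-4-[(2S)-4-oxo-2-phenyl-7-(triisopropylsilyloxy)chroman-8-yl]but-3-en-1-yl acetate | CC(=O)OC[C@](C)(O)/C=C\c1c(O[Si](C(C)C)(C(C)C)C(C)C)ccc2c1O[C@H](c1ccccc1)CC2=O
F3 | step 5 | (2S)-8-iodo-7-(triisopropylsilyloxy)flavanone | Ic1c(O[Si](C(C)C)(C(C)C)C(C)C)ccc2c1O[C@H](c1ccccc1)CC2=O
F4 | step 11 | (2R)-2-(diisopropylsilyloxy)-2-methylbut-3-en-1-yl acetate | CC(=O)OC[C@](C)(O[SiH](C(C)C)C(C)C)C=C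
F5 | step 11 | (2R)-2-[bromo(diisopropyl)silyloxy]-2-methylbut-3-en-1-yl acetate | CC(=O)OC[C@](C)(O[Si](Br)(C(C)C)C(C)C)C=C
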